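**Plan**

1. Germacrane numbering is used throughout: C1=C10 is the Z olefin (C14 on C10), C2 the carbinol, C4=C5 the E olefin (C15 on C4), C6 the lactone O–CH, C7 the fusion CH, C8 the acyloxy CH, C11=C13 the methylene and C12 the lactone carbonyl. Retrosynthetic cuts, in order: the O8 ester, the ring bond C9–C10, the lactone bond O6–C12, then C8–C9, C6–C7 and C2–C3.
2. Forward: enal 9 (C1–C6, C10, C14, C15, with the C10 iodide) and imide 17 (C7, C8, C11–C13) are joined by an aldol at C6–C7, and C9 is added as a chloromethyl group. The five-membered lactone is closed first (step 15) and the ten-membered ring second (step 16).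
3. Enabling feature: the C8 oxygen is β to the olefinic carbon C10 through the C9 methylene, which is the pattern left when an alkenyl group opens a terminal C8–C9 epoxide at C9. The seco compound is therefore a terminal epoxide carrying a (Z)-C10 alkenyl iodide, held by the trans C6–C7 lactone.
4. Stereocentres: C2 from a catalytic enantioselective vinylogous Mukaiyama aldol, C6 and C7 from an Evans syn aldol, C8 from a 1,3-anti reduction directed by the C6 hydroxyl, and the side-chain centre from methyl (S)-3-hydroxy-2-methylpropanoate.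
5. Olefin geometry: 4E from the vinylogous aldol; 1(10)Z from hydroxyl-directed trans-hydroalumination/iodination, carried through a stereoretentive nickel coupling.
6. End game after ring closure: acylation of O8 and removal of two silyl groups.

Key step: step 16

Remark: the CIP letters of C7 and C8 change along the route because substituent priorities change; the spatial arrangement does not.

**Route**

Step 1
Reactants: 1 methyl 3-methylbut-2-enoate
Product: 3 tert-butyl[(1-methoxy-3-methylbuta-1,3-dien-1-yl)oxy]dimethylsilane, via lithium dienolate 2 (not isolated)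
Conditions: LDA, THF, −78 °C; then TBSCl, DMPU, −78 °C → rt
Reagents that add atoms: tert-butylchlorodimethylsilane, CC(C)(C)[Si](C)(C)Cl
Why: Kinetic γ-deprotonation of the senecioate gives the cross-conjugated dienolate, which is silylated on oxygen (silyl ketene acetal formation).

Step 2
Reactants: 3 silyl dienol ether; 4 but-2-ynal
Product: 5 methyl (2E,5R)-5-hydroxy-3-methyloct-2-en-6-ynoate
Conditions: SiCl4 (1.1 equiv), BINAM-derived chiral bisphosphoramide (5 mol %, the enantiomer that directs Re-face attack), i-Pr2NEt (10 mol %), CH2Cl2, −78 °C; aq. NaHCO3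
Reagents that add atoms: none
Why: Catalytic enantioselective vinylogous Mukaiyama aldol addition, in which the phosphoramide-bound silicon Lewis acid activates the ynal, the dienolate attacks through its γ-carbon on the Re face to set C2 as R, and the s-trans diene should deliver the E C4=C5 olefin.

Step 3
Reactants: 5 methyl (2E,5R)-5-hydroxy-3-methyloct-2-en-6-ynoate
Product: 7 (2E,5R,6Z)-7-iodo-3-methylocta-2,6-diene-1,5-diol, via alkenylalanate 6 (not isolated)
Conditions: NaAlH2(OCH2CH2OMe)2 (3.5 equiv), THF, 0 °C → rt; EtOAc; then I2, THF, −78 → 0 °C; aq. sodium potassium tartrate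
Reagents that add atoms: iodine, II
Why: The propargylic alkoxide directs trans-hydroalumination (hydride to C1, aluminium to C10) so that iodinolysis with retention gives the Z C10 iodide, while the same hydride reduces the conjugated ester to the allylic alcohol by 1,2-addition.

Step 4
Reactants: 7 (2E,5R,6Z)-7-iodo-3-methylocta-2,6-diene-1,5-diol
Product: 8 (2E,5R,6Z)-5-hydroxy-7-iodo-3-methylocta-2,6-dienal
Conditions: TEMPO (10 mol %), PhI(OAc)2, CH2Cl2, rt
Reagents that add atoms: none
Why: Oxoammonium oxidation (TEMPO/PhI(OAc)2) discriminates the primary allylic alcohol from the secondary one and leaves the alkenyl iodide untouched.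

Step 5
Reactants: 8 (2E,5R,6Z)-5-hydroxy-7-iodo-3-methylocta-2,6-dienal
Product: 9 (2E,5R,6Z)-5-[(tert-butyldimethylsilyl)oxy]-7-iodo-3-methylocta-2,6-dienal
Conditions: TBSCl, imidazole, DMF, 0 °C → rt
Reagents that add atoms: tert-butylchlorodimethylsilane, CC(C)(C)[Si](C)(C)Cl
Why: Standard silylation of the secondary allylic alcohol masks O2 until the last step.

Step 6
Reactants: 10 3-chloro-2-(chloromethyl)prop-1-ene (threefold excess); 11 (4-methoxyphenyl)methanol
Product: 12 1-({[2-(chloromethyl)prop-2-en-1-yl]oxy}methyl)-4-methoxybenzene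
Conditions: NaH, THF/DMF, 0 °C → rt
Reagents that add atoms: none
Why: Williamson monoetherification of the symmetric bis-allylic dichloride, used in excess to suppress the bis-ether.

Step 7
Reactants: 12 2-(chloromethyl)allyl PMB ether
Product: 14 3-{[(4-methoxybenzyl)oxy]methyl}but-3-enoic acid, via allylmagnesium chloride 13 (not isolated)
Conditions: Mg turnings, THF, 0 °C (slow addition); then CO2, −40 °C → rt; 1 M HCl, 0 °C
Reagents that add atoms: carbon dioxide, O=C=O
Why: Allylic Grignard formation and carboxylation; the symmetric 2-substituted allyl unit makes α- and γ-attack on CO2 identical, so only the β,γ-unsaturated acid can form.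

Step 8
Reactants: 14 3-{[(4-methoxybenzyl)oxy]methyl}but-3-enoic acid; 15 (S)-4-benzyl-1,3-oxazolidin-2-one
Product: 17 (S)-4-benzyl-3-(3-{[(4-methoxybenzyl)oxy]methyl}but-3-enoyl)-1,3-oxazolidin-2-one, via mixed pivalic anhydride 16 (not isolated)
Conditions: PivCl, Et3N, THF, −20 °C; then 15, LiCl, −20 °C → rt
Reagents that add atoms: none
Why: Mixed-anhydride N-acylation of the oxazolidinone under LiCl/Et3N conditions, mild enough to keep the β,γ-olefin out of conjugation.

Step 9
Reactants: 17 N-acyl oxazolidinone; 9 silyloxy iodo enal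
Product: 19 (S)-4-benzyl-3-[(2S,3R,4E,7R,8Z)-7-[(tert-butyldimethylsilyl)oxy]-3-hydroxy-9-iodo-2-{3-[(4-methoxybenzyl)oxy]prop-1-en-2-yl}-5-methyldeca-4,8-dienoyl]-1,3-oxazolidin-2-one, via boron enolate 18 (not isolated)
Conditions: Bu2BOTf, i-Pr2NEt, CH2Cl2, −78 → 0 °C; then 9, −78 → 0 °C; pH 7 buffer, MeOH, H2O2, 0 °C
Reagents that add atoms: none
Why: Evans syn-aldol reaction, in which the Z boron enolate reacts at its α-carbon through a chair (Zimmerman–Traxler) transition state on the face away from the benzyl group, setting C7 (S here) and C6 (R) in the syn relationship that becomes the trans lactone fusion.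

Step 10
Reactants: 19 syn-aldol imide
Product: 20 (2S,3R,4E,7R,8Z)-7-[(tert-butyldimethylsilyl)oxy]-3-hydroxy-9-iodo-N-methoxy-2-{3-[(4-methoxybenzyl)oxy]prop-1-en-2-yl}-N,5-dimethyldeca-4,8-dienamide
Conditions: MeNH(OMe)·HCl, AlMe3, CH2Cl2, −20 → 0 °C; aq. sodium potassium tartrate
Reagents that add atoms: N,O-dimethylhydroxylamine hydrochloride, CNOC.Cl
Why: Aluminium amide transamination of the β-hydroxy imide (Weinreb amide formation), assisted by the free C6 hydroxyl, releases the auxiliary.

Step 11
Reactants: 20 Weinreb amide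
Product: 21 (3S,4R,5E,8R,9Z)-8-[(tert-butyldimethylsilyl)oxy]-1-chloro-4-hydroxy-10-iodo-3-{3-[(4-methoxybenzyl)oxy]prop-1-en-2-yl}-6-methylundeca-5,9-dien-2-one
Conditions: ICH2Cl (4 equiv), MeLi·LiBr (4 equiv, slow addition), THF, −78 °C; sat. NH4Cl
Reagents that add atoms: chloroiodomethane, ClCI
Why: Chloromethyllithium generated under Barbier conditions adds once to the Weinreb amide through the stable chelated tetrahedral intermediate; iodine–lithium exchange on ICH2Cl should be far faster than on the alkenyl iodide, and the first equivalent of base is consumed by the hydroxyl.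

Step 12
Reactants: 21 β-hydroxy chloromethyl ketone
Product: 22 (2S,3S,4R,5E,8R,9Z)-8-[(tert-butyldimethylsilyl)oxy]-1-chloro-10-iodo-3-{3-[(4-methoxybenzyl)oxy]prop-1-en-2-yl}-6-methylundeca-5,9-diene-2,4-diol
Conditions: Me4NBH(OAc)3, MeCN/AcOH (1:1), −30 °C
Reagents that add atoms: none
Why: Evans–Saksena reduction, in which the C6 hydroxyl binds the triacetoxyborohydride and delivers hydride intramolecularly through a chair to give the 1,3-anti diol, setting C8 (S here, R in the target).

Step 13
Reactants: 22 anti-diol chlorohydrin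
Product: 23 (3S,4R,5E,8R,9Z)-8-[(tert-butyldimethylsilyl)oxy]-10-iodo-1-[(4-methoxybenzyl)oxy]-6-methyl-2-methylidene-3-[(2S)-oxiran-2-yl]undeca-5,9-dien-4-ol
Conditions: K2CO3, MeOH, 0 °C
Reagents that add atoms: none
Why: Base-mediated 3-exo-tet closure of the chlorohydrin (Williamson epoxide formation) with retention at C8; as with 4-halo-1,3-diols under base, 1,2-closure should outpace attack of the C6 hydroxyl on C9.

Step 14
Reactants: 23 epoxy alcohol PMB ether
Product: 24 (3S,4R,5E,8R,9Z)-8-[(tert-butyldimethylsilyl)oxy]-10-iodo-6-methyl-2-methylidene-3-[(2S)-oxiran-2-yl]undeca-5,9-diene-1,4-diol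
Conditions: DDQ, CH2Cl2/pH 7 phosphate buffer (10:1), 0 °C; crude diol used at once
Reagents that add atoms: none
Why: Oxidative cleavage of the PMB ether by DDQ; neutral pH, low temperature and immediate use should keep the freed C12 hydroxyl from opening the epoxide in a 5-exo sense.

Step 15
Reactants: 24 epoxy 1,4-diol
Product: 26 (4S,5R)-5-[(1E,4R,5Z)-4-[(tert-butyldimethylsilyl)oxy]-6-iodo-2-methylhepta-1,5-dien-1-yl]-3-methylidene-4-[(2S)-oxiran-2-yl]oxolan-2-one, via lactol 25 (not isolated)
Conditions: TEMPO (20 mol %), PhI(OAc)2 (3 equiv), NaHCO3, CH2Cl2, 0 °C → rt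
Reagents that add atoms: none
Why: TEMPO/PhI(OAc)2 oxidative lactonisation of a 1,4-diol, in which the primary allylic alcohol is oxidised first, O6 closes to the lactol and a second oxidation gives the α-methylene lactone with the trans C6–C7 fusion fixed by the aldol.

Step 16
Reactants: 26 epoxy lactone (Z)-alkenyl iodide
Product: 28 (1(10)Z,2R,4E,6R,7R,8R)-2-[(tert-butyldimethylsilyl)oxy]-8-hydroxygermacra-1(10),4,11(13)-trien-12,6-olide, via iodohydrin 27 (not isolated)
Conditions: NiI2 (30 mol %), 4,4′-di-tert-butyl-2,2′-bipyridine (30 mol %), NaI (1 equiv), Et3N·HCl (1.5 equiv), Mn powder (5 equiv), DMPU, 25 °C; 26 added by syringe pump over 10 h (final 2 mM)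
Reagents that add atoms: none
Why: Proposed new method: iodide, assisted by the ammonium acid, opens the terminal epoxide reversibly at the unhindered C9 to the iodohydrin; zerovalent nickel inserts into the C10–I bond with retention, a monovalent nickel species abstracts iodine from C9, the primary C9 radical is captured at the alkenylnickel centre of the same molecule, and reductive elimination from trivalent nickel forges C9–C10 while manganese returns the catalyst. The closest known reaction is the intermolecular nickel-catalysed reductive coupling of terminal epoxides with aryl and alkenyl halides under iodide co-catalysis, which gives the same 2-hydroxyalkyl connectivity. The ten-membered ring closes by C(sp3)–C(sp2) reductive elimination from an eleven-membered nickelacycle and not by direct radical addition, so no β-oxygenated alkylmetal able to eliminate is formed. No stereocentre is created, and C8 keeps the epoxide configuration because only the C9–O bond breaks. The step needs terminal opening of the epoxide (secured by the unsubstituted C9), retention of the Z geometry (secured by the stereoretentive alkenylnickel pathway) and a C9 radical that lives long enough to reach nickel. The lactone closed in step 15 is there for this last point: it makes 5-exo attack of the radical on C5 a trans-bicyclo[3.3.0]octane closure, it removes the abstractable C12 hydrogens, and slow addition should keep intermolecular coupling down.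

Step 17
Reactants: 29 methyl (S)-3-hydroxy-2-methylpropanoate
Product: 30 methyl (S)-3-[(tert-butyldimethylsilyl)oxy]-2-methylpropanoate
Conditions: TBSCl, imidazole, CH2Cl2, 0 °C → rt
Reagents that add atoms: tert-butylchlorodimethylsilane, CC(C)(C)[Si](C)(C)Cl
Why: Standard silylation of the primary alcohol.

Step 18
Reactants: 30 methyl (S)-3-[(tert-butyldimethylsilyl)oxy]-2-methylpropanoate
Product: 31 (S)-3-[(tert-butyldimethylsilyl)oxy]-2-methylpropanoic acid
Conditions: LiOH, THF/MeOH/H2O, 0 °C; 1 M HCl to pH 4, 0 °C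
Reagents that add atoms: lithium hydroxide, [Li+].[OH-]
Why: Saponification of the methyl ester at low temperature, under which the α-stereocentre of this ester class should be retained.

Step 19
Reactants: 28 8-hydroxy germacranolide; 31 (S)-3-[(tert-butyldimethylsilyl)oxy]-2-methylpropanoic acid
Product: 32 (1(10)Z,2R,4E,6R,7R,8R)-2-[(tert-butyldimethylsilyl)oxy]-8-{[(2S)-3-[(tert-butyldimethylsilyl)oxy]-2-methylpropanoyl]oxy}germacra-1(10),4,11(13)-trien-12,6-olide
Conditions: EDC·HCl, DMAP, CH2Cl2, 0 °C → rt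
Reagents that add atoms: none
Why: Steglich esterification (carbodiimide/DMAP) of the only free hydroxyl, with the acyl stereocentre coming unchanged from 29.

Step 20
Reactants: 32 bis-silyl ether
Product: 33 (1(10)Z,2R,4E,6R,7R,8R)-2-hydroxy-8-{[(2S)-3-hydroxy-2-methylpropanoyl]oxy}germacra-1(10),4,11(13)-trien-12,6-olide
Conditions: HF·pyridine, pyridine, THF, 0 °C → rt
Reagents that add atoms: none
Why: Fluoride-mediated cleavage of both silyl ethers under buffered conditions that the α-methylene lactone and the β-hydroxy ester should tolerate.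

**Compound list**

1 | methyl 3-methylbut-2-enoate | CC(C)=CC(=O)OC | starting material
2 | lithium 1-methoxy-3-methylbuta-1,3-dien-1-olate | [Li+].[O-]C(OC)=CC(C)=C | intermediate
3 | tert-butyl[(1-methoxy-3-methylbuta-1,3-dien-1-yl)oxy]dimethylsilane | C=C(C)C=C(OC)O[Si](C)(C)C(C)(C)C | intermediate
4 | but-2-ynal | CC#CC=O | starting material
5 | methyl (2E,5R)-5-hydroxy-3-methyloct-2-en-6-ynoate | CC#C[C@H](O)C/C(C)=C/C(=O)OC | intermediate
6 | sodium cyclic (Z)-alkenylalanate of 5 with C6 reduced to the alkoxide | [Na+].[Na+].[O-]C/C=C(\C)C[C@H]1O[Al-](OCCOC)(OCCOC)C(C)=C1 | intermediate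
7 | (2E,5R,6Z)-7-iodo-3-methylocta-2,6-diene-1,5-diol | OC/C=C(\C)C[C@@H](O)/C=C(/C)I | intermediate
8 | (2E,5R,6Z)-5-hydroxy-7-iodo-3-methylocta-2,6-dienal | O=C/C=C(\C)C[C@@H](O)/C=C(/C)I | intermediate
9 | (2E,5R,6Z)-5-[(tert-butyldimethylsilyl)oxy]-7-iodo-3-methylocta-2,6-dienal | O=C/C=C(\C)C[C@@H](O[Si](C)(C)C(C)(C)C)/C=C(/C)I | intermediate
10 | 3-chloro-2-(chloromethyl)prop-1-ene | C=C(CCl)CCl | starting material
11 | (4-methoxyphenyl)methanol | COc1ccc(CO)cc1 | starting material
12 | 1-({[2-(chloromethyl)prop-2-en-1-yl]oxy}methyl)-4-methoxybenzene | C=C(CCl)COCc1ccc(OC)cc1 | intermediate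
13 | (2-{[(4-methoxybenzyl)oxy]methyl}prop-2-en-1-yl)magnesium chloride | C=C(C[Mg]Cl)COCc1ccc(OC)cc1 | intermediate
14 | 3-{[(4-methoxybenzyl)oxy]methyl}but-3-enoic acid | C=C(CC(=O)O)COCc1ccc(OC)cc1 | intermediate
15 | (S)-4-benzyl-1,3-oxazolidin-2-one | O=C1N[C@@H](Cc2ccccc2)CO1 | starting material
16 | mixed anhydride of 14 with pivalic acid | C=C(CC(=O)OC(=O)C(C)(C)C)COCc1ccc(OC)cc1 | intermediate
17 | (S)-4-benzyl-3-(3-{[(4-methoxybenzyl)oxy]methyl}but-3-enoyl)-1,3-oxazolidin-2-one | C=C(CC(=O)N1[C@@H](Cc2ccccc2)COC1=O)COCc1ccc(OC)cc1 | intermediate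
18 | (Z)-dibutylboron enolate of 17 | CCCCB(CCCC)O/C(=C\C(=C)COCc1ccc(OC)cc1)N1[C@@H](Cc2ccccc2)COC1=O | intermediate
19 | syn-aldol imide (germacrane C2 R, C6 R, C7 S; 4E, 1(10)Z) | C=C(COCc1ccc(OC)cc1)[C@H](C(=O)N1[C@@H](Cc2ccccc2)COC1=O)[C@H](O)/C=C(\C)C[C@@H](O[Si](C)(C)C(C)(C)C)/C=C(/C)I | intermediate
20 | Weinreb amide (C2 R, C6 R, C7 S) | C=C(COCc1ccc(OC)cc1)[C@H](C(=O)N(C)OC)[C@H](O)/C=C(\C)C[C@@H](O[Si](C)(C)C(C)(C)C)/C=C(/C)I | intermediate
21 | β-hydroxy chloromethyl ketone (C2 R, C6 R, C7 S) | C=C(COCc1ccc(OC)cc1)[C@H](C(=O)CCl)[C@H](O)/C=C(\C)C[C@@H](O[Si](C)(C)C(C)(C)C)/C=C(/C)I | intermediate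
22 | 6,8-anti-diol chlorohydrin (C2 R, C6 R, C7 S, C8 S) | C=C(COCc1ccc(OC)cc1)[C@H]([C@H](O)CCl)[C@H](O)/C=C(\C)C[C@@H](O[Si](C)(C)C(C)(C)C)/C=C(/C)I | intermediate
23 | 8,9-epoxy 6-alcohol, O12 PMB (C2 R, C6 R, C7 S, C8 S) | C=C(COCc1ccc(OC)cc1)[C@H]([C@H]1CO1)[C@H](O)/C=C(\C)C[C@@H](O[Si](C)(C)C(C)(C)C)/C=C(/C)I | intermediate
24 | 8,9-epoxy 6,12-diol (C2 R, C6 R, C7 S, C8 S) | C=C(CO)[C@H]([C@H]1CO1)[C@H](O)/C=C(\C)C[C@@H](O[Si](C)(C)C(C)(C)C)/C=C(/C)I | intermediate
25 | 6,12-lactol (oxolan-2-ol, both C12 epimers) of 24 | C=C1C(O)O[C@H](/C=C(\C)C[C@@H](O[Si](C)(C)C(C)(C)C)/C=C(/C)I)[C@H]1[C@H]2CO2 | intermediate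
26 | (4S,5R)-5-[(1E,4R,5Z)-4-[(tert-butyldimethylsilyl)oxy]-6-iodo-2-methylhepta-1,5-dien-1-yl]-3-methylidene-4-[(2S)-oxiran-2-yl]oxolan-2-one (9,10-seco epoxy lactone) | C=C1C(=O)O[C@H](/C=C(\C)C[C@@H](O[Si](C)(C)C(C)(C)C)/C=C(/C)I)[C@H]1[C@H]2CO2 | intermediate
27 | (4R,5R)-5-[(1E,4R,5Z)-4-[(tert-butyldimethylsilyl)oxy]-6-iodo-2-methylhepta-1,5-dien-1-yl]-4-[(1S)-1-hydroxy-2-iodoethyl]-3-methylideneoxolan-2-one | C=C1C(=O)O[C@H](/C=C(\C)C[C@@H](O[Si](C)(C)C(C)(C)C)/C=C(/C)I)[C@H]1[C@H](O)CI | intermediate
28 | (1(10)Z,2R,4E,6R,7R,8R)-2-[(tert-butyldimethylsilyl)oxy]-8-hydroxygermacra-1(10),4,11(13)-trien-12,6-olide | C=C1C(=O)O[C@@H]2/C=C(\C)C[C@@H](O[Si](C)(C)C(C)(C)C)/C=C(/C)C[C@@H](O)[C@@H]12 | intermediate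
29 | methyl (S)-3-hydroxy-2-methylpropanoate | COC(=O)[C@@H](C)CO | starting material
30 | methyl (S)-3-[(tert-butyldimethylsilyl)oxy]-2-methylpropanoate | COC(=O)[C@@H](C)CO[Si](C)(C)C(C)(C)C | intermediate
31 | (S)-3-[(tert-butyldimethylsilyl)oxy]-2-methylpropanoic acid | OC(=O)[C@@H](C)CO[Si](C)(C)C(C)(C)C | intermediate
32 | 2-O-TBS, 3′-O-TBS ether of the target | C=C1C(=O)O[C@@H]2/C=C(\C)C[C@@H](O[Si](C)(C)C(C)(C)C)/C=C(/C)C[C@@H](OC(=O)[C@@H](C)CO[Si](C)(C)C(C)(C)C)[C@@H]12 | intermediate
33 | (1(10)Z,2R,4E,6R,7R,8R)-2-hydroxy-8-{[(2S)-3-hydroxy-2-methylpropanoyl]oxy}germacra-1(10),4,11(13)-trien-12,6-olide | C=C1C(=O)O[C@@H]2/C=C(\C)C[C@@H](O)/C=C(/C)C[C@@H](OC(=O)[C@@H](C)CO)[C@@H]12 | target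

**Step count**

Total: 20 steps. Longest linear sequence: 15 steps (1–5, 9–16, 19, 20).

**Steps most likely to fail**

Step 16 (proposed new method). The C9 radical may not reach the nickel centre of its own molecule, which would give intermolecular coupling to oligomers or premature reduction of either terminus. Zerovalent nickel may also ionise the allylic C6–O bond of the lactone or engage the methylene lactone.

The fallback uses known chemistry only. It sets out from enal 9 and comes back at 28. It makes the C9–C10 bond by the established intermolecular coupling and closes the ring at C6–C7 instead.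
- Enal 9 is masked with HC(OMe)3/PPTS/MeOH as dimethyl acetal F1.
- Intermolecular nickel-catalysed reductive coupling of F1 with commercial (R)-2-{[(4-methoxybenzyl)oxy]methyl}oxirane (NiI2, bipyridine ligand, NaI, Et3N·HCl, Mn, DMPU) gives secondary alcohol F2. Its C8 configuration comes from the epoxide.
- Silylation (TESOTf, 2,6-lutidine) gives triethylsilyl ether F3.
- DDQ frees primary alcohol F4.
- Dess–Martin oxidation gives α-silyloxy aldehyde F5.
- Baylis–Hillman reaction with methyl acrylate (DABCO) gives allylic alcohol F6.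
- NBS/Me2S converts F6 with allylic transposition into (Z)-2-(bromomethyl)enoate F7.
- Oxalic acid on wet silica releases enal F8.
- Intramolecular allylation of the aldehyde by the allylic bromide under divalent chromium (CrCl2, THF/DMF, high dilution) forms C6–C7 and the ten-membered ring; this is the closure established for germacranolides. The γ-hydroxy ester lactonises to silyl-protected lactone F9. The anti adduct corresponds to the trans lactone; the facial sense relative to C8 would have to be confirmed.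
- PPTS in MeOH at 0 °C removes the triethylsilyl group selectively and returns 28.

Step 11. Halogen–lithium exchange at the alkenyl iodide, enolisation at C7 (with loss of configuration or olefin migration) or retro-aldol cleavage of the lithium alkoxide may compete with carbenoid addition.

The fallback sets out from 19 and comes back at 21, bypassing 20 and all organolithium reagents.
- O6 is silylated (TESOTf, 2,6-lutidine) to give silyl ether imide F10.
- LiOH/H2O2 (THF/H2O, 0 °C) cleaves the auxiliary to carboxylic acid F11.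
- Activation as the isobutyl carbonic anhydride (i-BuOCOCl, N-methylmorpholine, −20 °C) and treatment with diazomethane give diazoketone F12.
- HCl in dioxane/MeOH at 0 °C converts the diazoketone into the chloromethyl ketone and cleaves the triethylsilyl ether, giving 21.

Step 2. Enantiofacial discrimination may be insufficient with the small ynal, or conversion low because of its volatility.

The fallback sets out from 3 and 4 and comes back at 5.
- The vinylogous Mukaiyama aldol is run without a chiral catalyst (BF3·OEt2, CH2Cl2, −78 °C) to give racemic alcohol F13.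
- Kinetic resolution with Burkholderia cepacia lipase and vinyl acetate (tert-butyl methyl ether, 30 °C) should, by the empirical size rule with the slim propynyl group as the medium substituent, acetylate the S enantiomer to acetate F14 and leave the R alcohol 5, which is separated by chromatography.

**Further compounds**

F1 | step 16 | (2E,5R,6Z)-5-[(tert-butyldimethylsilyl)oxy]-7-iodo-1,1-dimethoxy-3-methylocta-2,6-diene | COC(OC)/C=C(\C)C[C@@H](O[Si](C)(C)C(C)(C)C)/C=C(/C)I
F2 | step 16 | coupled secondary alcohol (C8 R), O7 PMB, C6 dimethyl acetal | COC(OC)/C=C(\C)C[C@@H](O[Si](C)(C)C(C)(C)C)/C=C(/C)C[C@@H](O)COCc1ccc(OC)cc1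
F3 | step 16 | O8 triethylsilyl ether of F2 | COC(OC)/C=C(\C)C[C@@H](O[Si](C)(C)C(C)(C)C)/C=C(/C)C[C@@H](O[Si](CC)(CC)CC)COCc1ccc(OC)cc1
F4 | step 16 | C7 primary alcohol | COC(OC)/C=C(\C)C[C@@H](O[Si](C)(C)C(C)(C)C)/C=C(/C)C[C@@H](O[Si](CC)(CC)CC)CO
F5 | step 16 | C7 aldehyde | COC(OC)/C=C(\C)C[C@@H](O[Si](C)(C)C(C)(C)C)/C=C(/C)C[C@@H](O[Si](CC)(CC)CC)C=O
F6 | step 16 | Baylis–Hillman adduct (both C7 epimers) | COC(OC)/C=C(\C)C[C@@H](O[Si](C)(C)C(C)(C)C)/C=C(/C)C[C@@H](O[Si](CC)(CC)CC)C(O)C(=C)C(=O)OC
F7 | step 16 | (Z)-2-(bromomethyl)enoate, C6 dimethyl acetal | COC(OC)/C=C(\C)C[C@@H](O[Si](C)(C)C(C)(C)C)/C=C(/C)C[C@@H](O[Si](CC)(CC)CC)/C=C(\CBr)C(=O)OC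
F8 | step 16 | (Z)-2-(bromomethyl)enoate enal (6,7-seco precursor) | O=C/C=C(\C)C[C@@H](O[Si](C)(C)C(C)(C)C)/C=C(/C)C[C@@H](O[Si](CC)(CC)CC)/C=C(\CBr)C(=O)OC
F9 | step 16 | 8-O-triethylsilyl ether of 28 | C=C1C(=O)O[C@@H]2/C=C(\C)C[C@@H](O[Si](C)(C)C(C)(C)C)/C=C(/C)C[C@@H](O[Si](CC)(CC)CC)[C@@H]12
F10 | step 11 | O6 triethylsilyl ether of 19 | C=C(COCc1ccc(OC)cc1)[C@H](C(=O)N1[C@@H](Cc2ccccc2)COC1=O)[C@H](O[Si](CC)(CC)CC)/C=C(\C)C[C@@H](O[Si](C)(C)C(C)(C)C)/C=C(/C)I
F11 | step 11 | C8 carboxylic acid, O6 triethylsilyl | C=C(COCc1ccc(OC)cc1)[C@H](C(=O)O)[C@H](O[Si](CC)(CC)CC)/C=C(\C)C[C@@H](O[Si](C)(C)C(C)(C)C)/C=C(/C)I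
F12 | step 11 | diazomethyl ketone, O6 triethylsilyl | C=C(COCc1ccc(OC)cc1)[C@H](C(=O)C=[N+]=[N-])[C@H](O[Si](CC)(CC)CC)/C=C(\C)C[C@@H](O[Si](C)(C)C(C)(C)C)/C=C(/C)I
F13 | step 2 | racemic methyl (2E)-5-hydroxy-3-methyloct-2-en-6-ynoate | CC#CC(O)C/C(C)=C/C(=O)OC
F14 | step 2 | methyl (2E,5S)-5-acetoxy-3-methyloct-2-en-6-ynoate | CC#C[C@@H](OC(C)=O)C/C(C)=C/C(=O)OC
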